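The dihydropyran ring is opened at C4–C4a and C2 is raised to the acid level: the precursor is an achiral aryl 2-arylacrylate, the ester of 3,5-dimethoxy-4-prenylphenol with the B-ring atropic acid. A chiral Brønsted acid should trigger a 6-endo Friedel–Crafts conjugate addition of ring A onto the acrylate CH2 (C4); the mirror symmetry of the phenoxy ring makes C4a and C8 equivalent, and its 1,3,5-trioxygenation makes them nucleophilic. The planar lactone enol formed is protonated at C3 under catalyst control, so ring closure and the sole stereocentre arise in one operation. Lactone reduction and Mitsunobu closure of O1–C2 then give the isoflavan.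

Key step: step 7

Remark: isoflavan numbering is used (O1, C2, C3, C4, C4a, C5–C8, C8a; B ring primed); the target as drawn is the (3R)-isomer.

Step 1
Reactants: 1 1,3-dimethoxybenzene
Product: 3 1,3-dimethoxy-2-(3-methylbut-2-en-1-yl)benzene, via 2,6-dimethoxyphenyllithium 2 (not isolated)
Conditions: n-BuLi (1.1 equiv), THF, 0 °C → rt; then prenyl bromide, 0 °C → rt
Reagents that add atoms: 1-bromo-3-methylbut-2-ene (prenyl bromide), CC(C)=CCBr; n-butyllithium, [Li]CCCC (lithium of intermediate 2 only)
Why: Directed ortho-metalation removes the C2–H flanked by both methoxy groups, and the aryllithium then displaces bromide from the primary carbon of prenyl bromide (SN2 alkylation).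

Step 2
Reactants: 3 1,3-dimethoxy-2-(3-methylbut-2-en-1-yl)benzene
Product: 5 3,5-dimethoxy-4-(3-methylbut-2-en-1-yl)phenol, via pinacol arylboronate 4 (not isolated)
Conditions: [Ir(OMe)(cod)]2 (1.5 mol %), dtbpy (3 mol %), B2pin2 (1.0 equiv), THF, 60 °C; then aq NaOH, 30% H2O2, 0 °C
Reagents that add atoms: bis(pinacolato)diboron, CC1(C)OB(OC1(C)C)B1OC(C)(C)C(C)(C)O1 (boryl group of intermediate 4 only); hydrogen peroxide, OO (phenol oxygen)
Why: Sterically governed Ir-catalysed C–H borylation should take the only ring C–H that has no ortho substituent (para to the prenyl group) and leave the trisubstituted alkene alone, and alkaline peroxide oxidation of the C–B bond then gives the phenol without epoxidising an isolated alkene.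

Step 3
Reactants: 6 2,4-dihydroxyacetophenone
Product: 7 4-acetyl-3-hydroxyphenyl pivalate
Conditions: PivCl (1.05 equiv), Et3N, CH2Cl2, 0 °C
Reagents that add atoms: pivaloyl chloride, CC(C)(C)C(Cl)=O
Why: Selective O-acylation of the 4-OH is expected because the 2-OH is tied up in a hydrogen bond to the acetyl group and is more hindered.

Step 4
Reactants: 7 4-acetyl-3-hydroxyphenyl pivalate
Product: 9 8-acetyl-2,2-dimethyl-2H-chromen-5-yl pivalate, via tertiary propargyl aryl ether 8 (not isolated)
Conditions: 3-chloro-3-methylbut-1-yne, DBU, CuCl2 (1 mol %), MeCN, 0 °C → rt; aqueous wash, then o-xylene, 140 °C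
Reagents that add atoms: 3-chloro-3-methylbut-1-yne, CC(C)(Cl)C#C
Why: Cu-catalysed propargylic etherification of the remaining phenol is followed by the aromatic propargyl Claisen rearrangement to the only free ortho carbon, 1,5-H shift and oxa-6π electrocyclisation, so the pyran oxygen must come from the 2-OH.

Step 5
Reactants: 9 8-acetyl-2,2-dimethyl-2H-chromen-5-yl pivalate
Product: 10 2,2-dimethyl-8-[1-(trifluoromethylsulfonyloxy)ethenyl]-2H-chromen-5-yl pivalate
Conditions: KHMDS, THF, −78 °C; then PhNTf2, −78 → 0 °C
Reagents that add atoms: N-phenylbis(trifluoromethanesulfonimide), O=S(=O)(N(c1ccccc1)S(=O)(=O)C(F)(F)F)C(F)(F)F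
Why: The methyl ketone is the only enolisable site, and O-sulfonylation of its potassium enolate gives the enol triflate while the hindered pivalate is not attacked at low temperature.

Step 6
Reactants: 10 2,2-dimethyl-8-[1-(trifluoromethylsulfonyloxy)ethenyl]-2H-chromen-5-yl pivalate; 5 3,5-dimethoxy-4-(3-methylbut-2-en-1-yl)phenol
Product: 11 3,5-dimethoxy-4-(3-methylbut-2-en-1-yl)phenyl 2-[2,2-dimethyl-5-(pivaloyloxy)-2H-chromen-8-yl]prop-2-enoate
Conditions: Pd(OAc)2 (5 mol %), Xantphos (6 mol %), CO (1 atm), iPr2NEt, toluene, 60 °C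
Reagents that add atoms: carbon monoxide, [C-]#[O+]
Why: Pd-catalysed carbonylative esterification (aryloxycarbonylation) of an enol triflate: oxidative addition, CO insertion and capture of the acyl–Pd species by the phenol give the aryl acrylate in one convergent step.

Step 7
Reactants: 11 3,5-dimethoxy-4-(3-methylbut-2-en-1-yl)phenyl 2-[2,2-dimethyl-5-(pivaloyloxy)-2H-chromen-8-yl]prop-2-enoate
Product: 13 8-[(3R)-5,7-dimethoxy-6-(3-methylbut-2-en-1-yl)-2-oxochroman-3-yl]-2,2-dimethyl-2H-chromen-5-yl pivalate, via lactone enol 12 (not isolated)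
Conditions: 3,3'-bis(2,4,6-triisopropylphenyl)-BINOL N-triflylphosphoramide (10 mol %; antipode to be chosen so that 3R results), toluene, 4 Å MS, −30 °C
Reagents that add atoms: none
Why: Proposed new method: the chiral Brønsted acid activates the ester carbonyl of 11, the A-ring carbon ortho to the ester oxygen (also ortho and para to the two methoxy groups) adds to the acrylate CH2, and the catalyst anion relays the arene proton so that lactone enol 12 is formed inside the chiral pocket and is protonated at C3. The closest known reaction types are the acid-mediated cyclisation of aryl cinnamates and acrylates to 3,4-dihydrocoumarins, the tandem Friedel–Crafts conjugate addition/asymmetric protonation of α-substituted acrylates, and chiral N-triflylphosphoramide-catalysed cyclisations that end in an enantioselective enol protonation (Nazarov type). The pyranone ring closes in the 6-endo-trig mode. The C3 stereocentre is set in the proton transfer to the planar enol, with the face chosen by the catalyst, which should bind the enol OH through P=O and deliver the proton from N–H. Regioselectivity is not an issue because the two ortho positions of the 3,5-dimethoxy-4-prenylphenoxy ring are equivalent; chemoselectivity over the prenyl and chromene alkenes rests on the moderate acidity of the catalyst, the low temperature and the pivalate, which lowers the electron density of the B ring. The lactone is less basic than the acrylate and should not re-enolise at this temperature, so the configuration is expected to hold until the next step.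

Step 8
Reactants: 13 8-[(3R)-5,7-dimethoxy-6-(3-methylbut-2-en-1-yl)-2-oxochroman-3-yl]-2,2-dimethyl-2H-chromen-5-yl pivalate
Product: 14 8-[(2R)-1-hydroxy-3-[6-hydroxy-2,4-dimethoxy-3-(3-methylbut-2-en-1-yl)phenyl]propan-2-yl]-2,2-dimethyl-2H-chromen-5-ol
Conditions: crude 13 added to LiAlH4 (excess), THF, −20 → 0 °C; Rochelle salt work-up
Reagents that add atoms: none
Why: Hydride reduction of the aryl lactone to the primary alcohol and phenol also removes the pivalate reductively, is much faster than enolisation at low temperature so that C3 should be kept, and leaves isolated alkenes untouched.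

Step 9
Reactants: 14 8-[(2R)-1-hydroxy-3-[6-hydroxy-2,4-dimethoxy-3-(3-methylbut-2-en-1-yl)phenyl]propan-2-yl]-2,2-dimethyl-2H-chromen-5-ol
Product: 15 Kanzonol I, 8-[(3R)-5,7-dimethoxy-6-(3-methylbut-2-en-1-yl)-3,4-dihydro-2H-chromen-3-yl]-2,2-dimethyl-2H-chromen-5-ol
Conditions: PPh3, DIAD, THF (0.01 M), 0 °C → rt
Reagents that add atoms: none
Why: Intramolecular Mitsunobu etherification: the primary alcohol is activated as the alkoxyphosphonium ion and displaced by the ortho phenoxide (6-exo-tet), C3 is not involved, and high dilution disfavours intermolecular alkylation of the remote B-ring phenol.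

Compound list
1 | 1,3-dimethoxybenzene | COc1cccc(OC)c1 | starting material
2 | 2,6-dimethoxyphenyllithium | [Li]c1c(OC)cccc1OC | intermediate
3 | 1,3-dimethoxy-2-(3-methylbut-2-en-1-yl)benzene | COc1cccc(OC)c1CC=C(C)C | intermediate
4 | 2-[3,5-dimethoxy-4-(3-methylbut-2-en-1-yl)phenyl]-4,4,5,5-tetramethyl-1,3,2-dioxaborolane | COc1cc(B2OC(C)(C)C(C)(C)O2)cc(OC)c1CC=C(C)C | intermediate
5 | 3,5-dimethoxy-4-(3-methylbut-2-en-1-yl)phenol | COc1cc(O)cc(OC)c1CC=C(C)C | intermediate
6 | 2,4-dihydroxyacetophenone | CC(=O)c1ccc(O)cc1O | starting material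
7 | 4-acetyl-3-hydroxyphenyl pivalate | CC(=O)c1ccc(OC(=O)C(C)(C)C)cc1O | intermediate
8 | 4-acetyl-3-[(2-methylbut-3-yn-2-yl)oxy]phenyl pivalate | CC(=O)c1ccc(OC(=O)C(C)(C)C)cc1OC(C)(C)C#C | intermediate
9 | 8-acetyl-2,2-dimethyl-2H-chromen-5-yl pivalate | CC(=O)c1ccc(OC(=O)C(C)(C)C)c2c1OC(C)(C)C=C2 | intermediate
10 | 2,2-dimethyl-8-[1-(trifluoromethylsulfonyloxy)ethenyl]-2H-chromen-5-yl pivalate | C=C(OS(=O)(=O)C(F)(F)F)c1ccc(OC(=O)C(C)(C)C)c2c1OC(C)(C)C=C2 | intermediate
11 | 3,5-dimethoxy-4-(3-methylbut-2-en-1-yl)phenyl 2-[2,2-dimethyl-5-(pivaloyloxy)-2H-chromen-8-yl]prop-2-enoate | C=C(C(=O)Oc1cc(OC)c(CC=C(C)C)c(OC)c1)c1ccc(OC(=O)C(C)(C)C)c2c1OC(C)(C)C=C2 | intermediate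
12 | 8-[2-hydroxy-5,7-dimethoxy-6-(3-methylbut-2-en-1-yl)-4H-chromen-3-yl]-2,2-dimethyl-2H-chromen-5-yl pivalate (lactone enol) | COc1cc2c(c(OC)c1CC=C(C)C)CC(c1ccc(OC(=O)C(C)(C)C)c3c1OC(C)(C)C=C3)=C(O)O2 | intermediate
13 | 8-[(3R)-5,7-dimethoxy-6-(3-methylbut-2-en-1-yl)-2-oxochroman-3-yl]-2,2-dimethyl-2H-chromen-5-yl pivalate | COc1cc2c(c(OC)c1CC=C(C)C)C[C@H](c1ccc(OC(=O)C(C)(C)C)c3c1OC(C)(C)C=C3)C(=O)O2 | intermediate
14 | 8-[(2R)-1-hydroxy-3-[6-hydroxy-2,4-dimethoxy-3-(3-methylbut-2-en-1-yl)phenyl]propan-2-yl]-2,2-dimethyl-2H-chromen-5-ol | COc1cc(O)c(C[C@H](c2ccc(O)c3c2OC(C)(C)C=C3)CO)c(OC)c1CC=C(C)C | intermediate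
15 | Kanzonol I, 8-[(3R)-5,7-dimethoxy-6-(3-methylbut-2-en-1-yl)-3,4-dihydro-2H-chromen-3-yl]-2,2-dimethyl-2H-chromen-5-ol | COc1cc2c(c(OC)c1CC=C(C)C)C[C@H](c1ccc(O)c3c1OC(C)(C)C=C3)CO2 | target

Total step count: 9. Longest linear sequence: 7 steps (6 → 7 → 9 → 10 → 11 → 13 → 14 → 15); the A-ring branch (1 → 3 → 5) joins at step 6.

Steps most likely to fail

1. Step 7 (Proposed new method). The proton transfer to the enol may show poor facial discrimination, the lactone may re-enolise under the acid so that the enantiomeric purity erodes, or the ring closure may be too slow at the acidity that the two alkenes tolerate. The fallback uses known chemistry, sets out from 11 and returns at 14. Ring closure with an achiral Lewis acid (Sc(OTf)3, 10 mol %, CH2Cl2, 0 °C), the established acid-mediated hydroarylation of aryl acrylates, should give the racemic lactone F1. F1 is then hydrogenated under dynamic kinetic resolution with an Ir–SpiroPAP catalyst (H2 10 atm, KOtBu in excess, n-PrOH, rt; catalyst antipode chosen for R). The alkoxide opens the lactone to the propyl ester, epimerises the α-aryl centre continuously and removes the pivalate, while the chiral iridium hydride reduces one ester enantiomer faster, so that 14 is expected directly. The stereocentre then comes from a stereoconvergent reduction and not from the ring closure.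

2. Step 2. The iridium boryl catalyst may attack or isomerise the prenyl alkene, or borylate partly next to a methoxy group. The fallback sets out from 1 and returns at 5, and puts the C–O bond in before the prenyl group. Compound 1, which has no alkene, is borylated at C5 under the same iridium conditions to the pinacol boronate F2 and oxidised (NaOH, H2O2) to 3,5-dimethoxyphenol F3. TIPSCl and imidazole in DMF give the triisopropylsilyl ether F4. n-BuLi (THF, 0 °C) is expected to lithiate between the two methoxy groups, because the bulky silyl ether shields its own ortho positions and coordinates poorly, giving the aryllithium F5. Prenyl bromide converts F5 into the prenylated silyl ether F6, and TBAF in THF releases 5.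

3. Step 9. The unprotected B-ring phenol may be alkylated intermolecularly, or displacement at the β-branched alkoxyphosphonium carbon may be slow enough for hydrazide alkylation to take over. The fallback sets out from 14 and returns at 15, and separates activation from ring closure. Appel bromination (CBr4, PPh3, CH2Cl2, 0 °C), which leaves phenols untouched, should give the primary bromide F7. Slow addition of F7 to K2CO3 in acetone then closes O1–C2 by an intramolecular Williamson etherification (6-exo-tet) to give 15.

Further compounds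
F1 | step 7 | rac-8-[5,7-dimethoxy-6-(3-methylbut-2-en-1-yl)-2-oxochroman-3-yl]-2,2-dimethyl-2H-chromen-5-yl pivalate | COc1cc2c(c(OC)c1CC=C(C)C)CC(c1ccc(OC(=O)C(C)(C)C)c3c1OC(C)(C)C=C3)C(=O)O2
F2 | step 2 | 2-(3,5-dimethoxyphenyl)-4,4,5,5-tetramethyl-1,3,2-dioxaborolane | COc1cc(OC)cc(B2OC(C)(C)C(C)(C)O2)c1
F3 | step 2 | 3,5-dimethoxyphenol | COc1cc(O)cc(OC)c1
F4 | step 2 | (3,5-dimethoxyphenoxy)tri(propan-2-yl)silane | COc1cc(O[Si](C(C)C)(C(C)C)C(C)C)cc(OC)c1
F5 | step 2 | [2,6-dimethoxy-4-(triisopropylsilyloxy)phenyl]lithium | [Li]c1c(OC)cc(O[Si](C(C)C)(C(C)C)C(C)C)cc1OC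
F6 | step 2 | [3,5-dimethoxy-4-(3-methylbut-2-en-1-yl)phenoxy]tri(propan-2-yl)silane | COc1cc(O[Si](C(C)C)(C(C)C)C(C)C)cc(OC)c1CC=C(C)C
F7 | step 9 | 8-[(2R)-1-bromo-3-[6-hydroxy-2,4-dimethoxy-3-(3-methylbut-2-en-1-yl)phenyl]propan-2-yl]-2,2-dimethyl-2H-chromen-5-ol | COc1cc(O)c(C[C@H](c2ccc(O)c3c2OC(C)(C)C=C3)CBr)c(OC)c1CC=C(C)C
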